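## Structural features

The target is an open-chain butan-1-ol (C1 to C4) carrying two identical 2,4,5-trimethoxyphenyl groups: ring A on the carbinol carbon C1 and ring B on C3, which also bears the C4 methyl group. The two arenes are the only rings. The stereocenters C1 (R) and C3 (S) are both benzylic and are separated by the C2 methylene, so they stand in a 1,3-relationship across a freely rotating chain and neither can be relied on to induce the other. The fragile group is the C1 hydroxyl: ring A has methoxy groups ortho and para to C1, so the alcohol ionises easily under acid, which would epimerise C1, eliminate to the styrene, form ethers or close an indane by Friedel–Crafts attack on ring B. The electron-rich rings also exclude strong oxidants and electrophiles, whereas the six methyl ethers are robust and are all present in commercial arenes. The real difficulty is absolute control at two remote benzylic centers in a chain with no other handle, with the labile carbinol made as late as possible. The key step exploits the identity of ring A and ring B: C1–C2–C3 with its two aryl groups corresponds to a symmetric 1,3-diarylallyl cation. Joining C4 to one of its two enantiotopic termini creates C3 and leaves a C1=C2 double bond conjugated with ring A only, which marks C1 as the site for oxygen.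

## Logic of the disconnections

13 ⇒ 11 (through 12). The C1–O bond is cut; in the forward sense it is made through a C1–B bond. The reason is that the acid-labile carbinol then appears only in the last operation, and the C1=C2 alkene of 11, conjugated with ring A alone, tells a metal hydride where to place the metal. The gain is the removal of one stereocenter and of the only protic group. The demand is Markovnikov regiochemistry, face selection by the catalyst that overrides the remote C3 center, and retention in the C–B to C–O exchange.

11 ⇒ 9 (through 10). Two C4–H bonds are exchanged for C4–S bonds. A methyl anion cannot serve as a soft nucleophile, whereas two sulfonyl groups turn C4 into a stabilised carbanion that is compatible with allyl-metal chemistry. The gain is that the methyl group becomes a bought reagent. The demand is a reductive C–S cleavage that spares the E alkene and does not touch the C3–H bond.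

9 ⇒ 7 + 8. The C3–C4 bond is cut. Because the two aryl groups are the same, the electrophile is a symmetric allyl unit, so regiochemistry is not an issue and a racemic precursor suffices. The gain is the loss of all stereochemistry and a split into two simple pieces. The demand is that a chiral catalyst chooses between the two enantiotopic termini, and that ionisation of 7 without the catalyst is kept negligible. For that reason the leaving group is one that releases its own base, so that no stoichiometric base is present.

7 ⇒ 4 + 5 (through 6). The O–C(=O) bond of the carbonate is cut. The gain is a plain allylic alcohol. The demand is an acylation free of acid and amine hydrochloride, hence by way of the preformed alkoxide at low temperature, because the allyl system is stabilised by two donor-substituted rings. Allylic transposition is degenerate and cannot give an isomer.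

4 ⇒ 3. The C–H bond of the carbinol is cut, which leads back to the enone. The gain is a crystalline, achiral, conjugated ketone. The demand is 1,2-reduction over 1,4-reduction in a medium that is neither protic nor Lewis acidic. The carbonyl carbon and the β-carbon of 3 become equivalent later, so it does not matter which of them ends as C1.

3 ⇒ 1 + 2. The C=C bond of the enone is cut (aldol condensation). Both halves are commercial arenes that already carry the full oxygenation pattern. The gain is complete: no arene functionalisation remains. The demand is slight, since only 2 can enolise and only 1 can act as the non-enolisable electrophile.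

## Other disconnections considered

Alternative 1: The cut takes ring A apart: three of its ring C–C bonds are formed last, from the carbene carbon and vinyl group of chromium carbene complex A3, the two alkyne carbons of A2 and one carbonyl ligand. The forward key step is a Dötz benzannulation: alkyne insertion, CO insertion to a vinylketene, six-electron electrocyclisation and tautomerisation give the 4-methoxyphenol A1 with the chain ortho to the new hydroxyl. O-methylation and desilylation would follow. In its favour, the substitution pattern of ring A is fixed by the mechanism (the larger alkyne substituent ends next to the CO-derived carbon). It also does not depend on the two rings being identical and avoids every ionisable diarylallyl intermediate; on these two points it is the better of the chosen plan. Against it here, ring A is commercial in fully oxygenated form, so the arene construction solves a problem the target does not pose. Both stereocenters must already be present in A2, which needs its own asymmetric synthesis of several steps. Chromium is used stoichiometrically, A3 is a sensitive complex, and A1 is an air-sensitive hydroquinone monoether. The sequence would likely exceed ten steps against six, with no gain in stereocontrol.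

Alternative 2: The cut is the C1–C2 bond. In the forward key step aldehyde 1 reacts with the 2-arylallyl boronate A5 under a chiral phosphoric acid through a closed chair transition state to give the homoallylic alcohol A4. The C3 center then has to come from face-selective hydrogenation of the 1,1-disubstituted alkene. In its favour, the C1 stereocenter is set in the same event as a C–C bond by a highly ordered mechanism, without a transition metal and without any allyl cation. On the reliability of the C1 center it is the equal or the better of the chosen plan, and its step count (about two steps to A5, then two more) is equal or slightly lower. Against it here, 1 is a deactivated electrophile, 2-aryl substitution on the boronate is less usual than the parent reagents, and A4 is an acid-labile benzylic alcohol exposed to a Brønsted acid. The main weakness is that the difficulty moves to C3. Hydrogenation of an α-alkylstyrene with only a homoallylic hydroxyl as a handle offers modest face control, and acidic cationic hydrogenation catalysts could ionise or hydrogenolyse the benzylic C–O bond. The two plans are thus mirror images in risk: the chosen one sets C3 by a well-understood π-allyl mechanism and leaves C1 to an alkene hydrofunctionalisation, whereas this one sets C1 securely and leaves C3 to an alkene hydrogenation.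

Alternative 3: The cut is the bond between ring A and C1. In the forward key step the carbamate A7 is deprotonated by an alkyllithium–chiral diamine base, the configurationally stable α-lithiated carbamate captures the aryl boronate A8, and 1,2-migration of the aryl group with loss of the carbamate gives the benzylic boronate A6. A6 is the same compound as intermediate 12 of the chosen route, so both plans end with the same oxidation. In its favour, C1 is set by a stereospecific, reagent-controlled migration that is independent of C3. This is the equal or the better of the copper hydride step of the chosen plan in predictability. Against it here, C3 must be set beforehand in A7 by separate asymmetric chemistry, and the base and diamine are stoichiometric at low temperature. Ring B of A7 has a C–H flanked by two methoxy groups that invites competing ortho-lithiation, and A8 is an ortho-substituted boronate that forms the ate complex slowly. The longest linear sequence would be about equal to that of the chosen plan, with one or two more steps in total and no use of the symmetry of the target.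

Key step: step 4

Assumption: the sense of induction of (R)-iPr-PHOX in step 4 and of (S)-DTBM-SEGPHOS in step 6 is assigned by analogy with 1,3-diphenylallyl esters and β-alkylstyrenes; both antipodes of each ligand are commercial, so a reversed sense on these ortho-methoxylated substrates would be met by exchanging the antipode without changing the route.

## Route

Step 1
Reactants: 1 2,4,5-trimethoxybenzaldehyde; 2 1-(2,4,5-trimethoxyphenyl)ethanone
Product: 3 (E)-1,3-bis(2,4,5-trimethoxyphenyl)prop-2-en-1-one
Conditions: KOH (40 % aq.), EtOH, rt
Reagents that add atoms: none
Why: Claisen–Schmidt (crossed aldol) condensation: 2 is the only enolisable partner and 1 the only non-enolisable electrophile, so a single cross-product is expected, and E1cB loss of water gives the conjugated E enone, which should crystallise from the medium.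

Step 2
Reactants: 3 (E)-1,3-bis(2,4,5-trimethoxyphenyl)prop-2-en-1-one
Product: 4 rac-(E)-1,3-bis(2,4,5-trimethoxyphenyl)prop-2-en-1-ol
Conditions: iBu2AlH (1.2 equiv.), CH2Cl2, −78 °C; aq. potassium sodium tartrate, 0 °C
Reagents that add atoms: none
Why: 1,2-Reduction of an enone by an electrophilic aluminium hydride: coordination to the carbonyl oxygen delivers hydride to the carbonyl carbon and not to the β-carbon, and the aprotic medium with a neutral tartrate work-up avoids the solvolysis that a trivalent cerium salt in methanol could provoke in so ionisable an alcohol; no stereocontrol is wanted because both enantiomers converge in step 4.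

Step 3
Reactants: 4 rac-(E)-1,3-bis(2,4,5-trimethoxyphenyl)prop-2-en-1-ol; 5 methyl chloroformate
Product: 7 rac-(E)-1,3-bis(2,4,5-trimethoxyphenyl)allyl methyl carbonate, via lithium alkoxide 6 (not isolated)
Conditions: n-BuLi (1.0 equiv.), THF, −78 °C; then 5 (1.3 equiv.), −78 to 0 °C; aq. NaHCO3; used crude
Reagents that add atoms: n-butyllithium, [Li]CCCC (lithium of 6; none of its atoms stays in 7)
Why: O-Acylation of a preformed lithium alkoxide with a chloroformate (carbonate formation): O–H deprotonation at −78 °C is far faster than ring metalation, no acid or amine hydrochloride is ever present, and the only salt formed is LiCl in cold THF; allylic transposition would be degenerate, and 7 should be used at once without chromatography on silica.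

Step 4
Reactants: 7 rac-(E)-1,3-bis(2,4,5-trimethoxyphenyl)allyl methyl carbonate; 8 bis(phenylsulfonyl)methane
Product: 9 (S,E)-4,4-bis(phenylsulfonyl)-1,3-bis(2,4,5-trimethoxyphenyl)but-1-ene
Conditions: [Pd(C3H5)Cl]2 (2.5 mol %), (R)-iPr-PHOX (6 mol %), Cs2CO3 (5 mol %), 8 (1.2 equiv.), CH2Cl2, 0 °C
Reagents that add atoms: none
Why: Tsuji–Trost asymmetric allylic alkylation of the stereoconvergent type, whose closest known case is the alkylation of racemic 1,3-diphenylallyl acetates and carbonates with malonates and bis(sulfonyl)methanes under palladium phosphinooxazoline catalysis. The ligated zerovalent palladium, formed when the first sulfonyl carbanion removes the allyl ligand of the precatalyst, ionises either enantiomer of 7 with inversion to one and the same syn,syn-1,3-diaryl-π-allyl palladium cation, whose allyl ligand has a mirror plane because ring A and ring B are identical. The methyl carbonate anion loses CO2 to give methoxide, which deprotonates 8, so the nucleophile is produced only as fast as the π-allyl complex and no stoichiometric base is present to feed an uncatalysed substitution. The soft carbanion attacks outer-sphere, anti to palladium, and forms the C3–C4 bond; no ring is closed. The C3 stereocenter is controlled by the ligand alone: the P,N chelate makes the two allyl termini unequal, and attack at the terminus trans to phosphorus in the favoured, rapidly equilibrating exo complex is expected to give 3S with the (R)-ligand. The only selectivity required is this choice between enantiotopic termini, since attack at either end gives the same constitution and the syn,syn geometry of the complex secures the E alkene. A second allylation of 9 is not expected because its remaining C–H is flanked by the branched C3 and two sulfonyl groups. The low temperature and a short reaction time are chosen to limit ionisation of 7 without palladium and re-ionisation of 9 with it.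

Step 5
Reactants: 9 (S,E)-4,4-bis(phenylsulfonyl)-1,3-bis(2,4,5-trimethoxyphenyl)but-1-ene
Product: 11 (S,E)-1,3-bis(2,4,5-trimethoxyphenyl)but-1-ene, via monosulfone 10 (not isolated)
Conditions: Mg turnings (20 equiv.), MeOH–THF (3:1), 0 °C to rt
Reagents that add atoms: none
Why: Reductive desulfonylation by magnesium dissolving in methanol (single-electron transfer): each C–S bond is cleaved by two electrons and one proton, the geminal bis-sulfone first and the primary sulfone 10 second; the donor-substituted styrene is a poor electron acceptor and C3–H is far too weakly acidic for Mg(OMe)2, so the E alkene and the C3 configuration should be retained.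

Step 6
Reactants: 11 (S,E)-1,3-bis(2,4,5-trimethoxyphenyl)but-1-ene
Product: 13 (1R,3S)-1,3-bis(2,4,5-trimethoxyphenyl)butan-1-ol, via pinacolboronate 12 (not isolated)
Conditions: CuCl (5 mol %), NaOtBu (10 mol %), (S)-DTBM-SEGPHOS (5.5 mol %), HBpin (2 equiv.), toluene, rt to 40 °C; then NaBO3·4H2O, THF–H2O, rt
Reagents that add atoms: pinacolborane, CC1(C)OBOC1(C)C (boron and pinacol of 12; only its hydrogen stays in 13); sodium perborate tetrahydrate, O.O.O.O.[Na+].[O-]OB=O (hydroxyl oxygen of 13)
Why: Copper hydride-catalysed asymmetric Markovnikov hydroboration of a β-substituted vinylarene followed by stereoretentive C–B oxidation: the ligated monovalent copper hydride adds syn across C1=C2 with copper at benzylic C1 (only ring A is conjugated), σ-bond metathesis with pinacolborane gives 12 with retention, and perborate oxidation proceeds by 1,2-migration with retention. The C1 stereocenter is set by the bisphosphine, which selects the Re face at C1 for 1R and is expected to override the remote C3 center; oxidation in the same flask avoids handling the electron-rich benzylic boronate, and the work-up is kept neutral to protect the carbinol.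

## Compound list

1 | 2,4,5-trimethoxybenzaldehyde | COc1cc(OC)c(C=O)cc1OC | starting material
2 | 1-(2,4,5-trimethoxyphenyl)ethanone | COc1cc(OC)c(C(C)=O)cc1OC | starting material
3 | (E)-1,3-bis(2,4,5-trimethoxyphenyl)prop-2-en-1-one | COc1cc(OC)c(/C=C/C(=O)c2cc(OC)c(OC)cc2OC)cc1OC | intermediate
4 | rac-(E)-1,3-bis(2,4,5-trimethoxyphenyl)prop-2-en-1-ol | COc1cc(OC)c(/C=C/C(O)c2cc(OC)c(OC)cc2OC)cc1OC | intermediate
5 | methyl chloroformate | COC(Cl)=O | starting material
6 | lithium rac-(E)-1,3-bis(2,4,5-trimethoxyphenyl)prop-2-en-1-olate | COc1cc(OC)c(/C=C/C([O-])c2cc(OC)c(OC)cc2OC)cc1OC.[Li+] | intermediate
7 | rac-(E)-1,3-bis(2,4,5-trimethoxyphenyl)allyl methyl carbonate | COc1cc(OC)c(/C=C/C(OC(=O)OC)c2cc(OC)c(OC)cc2OC)cc1OC | intermediate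
8 | bis(phenylsulfonyl)methane | O=S(=O)(CS(=O)(=O)c1ccccc1)c1ccccc1 | starting material
9 | (S,E)-4,4-bis(phenylsulfonyl)-1,3-bis(2,4,5-trimethoxyphenyl)but-1-ene | COc1cc(OC)c(/C=C/[C@H](C(S(=O)(=O)c3ccccc3)S(=O)(=O)c3ccccc3)c2cc(OC)c(OC)cc2OC)cc1OC | intermediate
10 | (S,E)-4-(phenylsulfonyl)-1,3-bis(2,4,5-trimethoxyphenyl)but-1-ene | COc1cc(OC)c(/C=C/[C@H](CS(=O)(=O)c3ccccc3)c2cc(OC)c(OC)cc2OC)cc1OC | intermediate
11 | (S,E)-1,3-bis(2,4,5-trimethoxyphenyl)but-1-ene | COc1cc(OC)c(/C=C/[C@H](C)c2cc(OC)c(OC)cc2OC)cc1OC | intermediate
12 | 2-[(1R,3S)-1,3-bis(2,4,5-trimethoxyphenyl)butyl]-4,4,5,5-tetramethyl-1,3,2-dioxaborolane | COc1cc(OC)c([C@H](B3OC(C)(C)C(C)(C)O3)C[C@H](C)c2cc(OC)c(OC)cc2OC)cc1OC | intermediate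
13 | (1R,3S)-1,3-bis(2,4,5-trimethoxyphenyl)butan-1-ol | COc1cc(OC)c([C@H](O)C[C@H](C)c2cc(OC)c(OC)cc2OC)cc1OC | target

## Step count and least certain steps

Total step count: 6. Longest linear sequence: 6 steps, from 1 or 2 to 13; compounds 5 and 8 are bought.

Step 4 (key step). The most likely failure is loss of enantiocontrol. One path is ionisation of 7 without palladium, followed by unselective capture of the free, symmetric cation. The other is re-ionisation of 9 by palladium, since the bis-sulfonyl carbanion is a fair leaving group from an allyl system stabilised by two donor-substituted rings. Slow attack of the bulky carbanion at termini flanked by ortho-methoxy groups would give both processes more time. The fallback makes the C3 center by conjugate arylation, which involves no allyl cation, and sets out from 2. Aldol addition of its lithium enolate (LiN(iPr)2, THF, −78 °C) to acetaldehyde should give rac-3-hydroxy-1-(2,4,5-trimethoxyphenyl)butan-1-one F1. Dehydration (cat. p-TsOH, toluene, 60 °C) should give (E)-1-(2,4,5-trimethoxyphenyl)but-2-en-1-one F2. Hayashi–Miyaura addition of commercial 2,4,5-trimethoxyphenylboronic acid ([Rh(OH)((R)-binap)]2, dioxane–H2O, 35 °C; the ligand antipode is chosen for 3S by analogy with linear E enones) should give (S)-1,3-bis(2,4,5-trimethoxyphenyl)butan-1-one F3. Corey–Bakshi–Shibata reduction ((S)-2-methyl-CBS-oxazaborolidine, BH3·SMe2, THF, −20 °C), with the aryl group as the large substituent, should give the 1R alcohol, so the fallback comes back to the route at 13.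

Step 6. The most likely failure is slow hydrocupration, because the donor-substituted arene makes the alkene a poor acceptor for the hydride and the β-carbon carries a branched benzylic substituent. The consequences would be incomplete conversion or simple reduction of the alkene, and erosion of face selection if the C3 center and the ortho-methoxy group oppose the ligand. The fallback sets out from 11 and separates regiochemistry from stereochemistry. Mukaiyama hydration (Co(acac)2 cat., PhSiH3, O2, iPrOH–THF, rt) transfers a hydrogen atom to C2, and the benzylic C1 radical is captured by O2. This should give (3S)-1,3-bis(2,4,5-trimethoxyphenyl)butan-1-ol as a mixture of C1 epimers F4. Oxidation with MnO2 (CH2Cl2, rt) should converge on (S)-1,3-bis(2,4,5-trimethoxyphenyl)butan-1-one F3, which is reduced with the (S)-oxazaborolidine and BH3·SMe2 as described under step 4. The fallback comes back to the route at 13.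

Step 3. The most likely failure is decomposition of 7 as it forms: attack of chloride or of alkoxide 6 on the carbonate, or ionisation on concentration, all favoured by the stability of the diarylallyl cation. The fallback sets out from 4 and changes both the leaving group and the way the nucleophile is generated. Acetylation (Ac2O, Et3N, cat. DMAP, CH2Cl2, 0 °C), free of chloride and strong base, should give rac-(E)-1,3-bis(2,4,5-trimethoxyphenyl)allyl acetate F5. F5 is then alkylated with 8 under the same palladium–phosphinooxazoline catalyst with N,O-bis(trimethylsilyl)acetamide and cat. KOAc (CH2Cl2, 0 °C), where the carbanion arises by silyl transfer and not from the leaving group. The fallback comes back to the route at 9.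

Step 2. The most likely failure is loss of 4 by ionisation during aqueous work-up, concentration or chromatography, with minor conjugate reduction as a second concern. The fallback sets out from 1 and never handles the free alcohol. Wittig reaction with Ph3P=CHCHO (toluene, 80 °C) should give (E)-3-(2,4,5-trimethoxyphenyl)prop-2-enal F6. (2,4,5-Trimethoxyphenyl)lithium F7, made from commercial 1-bromo-2,4,5-trimethoxybenzene and n-BuLi (THF, −78 °C), should add 1,2 to F6 and give the alkoxide directly. The fallback comes back to the route at 6, which is acylated in the same flask with 5 as in step 3.

## Further compounds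

F1 | step 4 | rac-3-hydroxy-1-(2,4,5-trimethoxyphenyl)butan-1-one | COc1cc(OC)c(C(=O)CC(C)O)cc1OC
F2 | step 4 | (E)-1-(2,4,5-trimethoxyphenyl)but-2-en-1-one | COc1cc(OC)c(C(=O)/C=C/C)cc1OC
F3 | step 4 | (S)-1,3-bis(2,4,5-trimethoxyphenyl)butan-1-one | COc1cc(OC)c(C(=O)C[C@H](C)c2cc(OC)c(OC)cc2OC)cc1OC
F4 | step 6 | (3S)-1,3-bis(2,4,5-trimethoxyphenyl)butan-1-ol, mixture of C1 epimers | COc1cc(OC)c(C(O)C[C@H](C)c2cc(OC)c(OC)cc2OC)cc1OC
F5 | step 3 | rac-(E)-1,3-bis(2,4,5-trimethoxyphenyl)allyl acetate | COc1cc(OC)c(/C=C/C(OC(C)=O)c2cc(OC)c(OC)cc2OC)cc1OC
F6 | step 2 | (E)-3-(2,4,5-trimethoxyphenyl)prop-2-enal | COc1cc(OC)c(/C=C/C=O)cc1OC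
F7 | step 2 | (2,4,5-trimethoxyphenyl)lithium | [Li]c1cc(OC)c(OC)cc1OC
A1 | alternative 1 | 2-[(1R,3S)-1-(tert-butyldimethylsilyloxy)-3-(2,4,5-trimethoxyphenyl)butyl]-4,5-dimethoxyphenol | COc1cc(O)c([C@H](O[Si](C)(C)C(C)(C)C)C[C@H](C)c2cc(OC)c(OC)cc2OC)cc1OC
A2 | alternative 1 | tert-butyldimethyl{[(3R,5S)-5-(2,4,5-trimethoxyphenyl)hex-1-yn-3-yl]oxy}silane | C#C[C@H](O[Si](C)(C)C(C)(C)C)C[C@H](C)c1cc(OC)c(OC)cc1OC
A3 | alternative 1 | pentacarbonyl[methoxy(1-methoxyvinyl)carbene]chromium | COC(=C)C(OC)=[Cr](=C=O)(=C=O)(=C=O)(=C=O)=C=O
A4 | alternative 2 | (R)-1,3-bis(2,4,5-trimethoxyphenyl)but-3-en-1-ol | COc1cc(OC)c([C@H](O)CC(=C)c2cc(OC)c(OC)cc2OC)cc1OC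
A5 | alternative 2 | 4,4,5,5-tetramethyl-2-[2-(2,4,5-trimethoxyphenyl)prop-2-en-1-yl]-1,3,2-dioxaborolane | COc1cc(OC)c(C(=C)CB2OC(C)(C)C(C)(C)O2)cc1OC
A6 | alternative 3 | 2-[(1R,3S)-1,3-bis(2,4,5-trimethoxyphenyl)butyl]-4,4,5,5-tetramethyl-1,3,2-dioxaborolane | COc1cc(OC)c([C@H](B3OC(C)(C)C(C)(C)O3)C[C@H](C)c2cc(OC)c(OC)cc2OC)cc1OC
A7 | alternative 3 | (S)-3-(2,4,5-trimethoxyphenyl)butyl N,N-diisopropylcarbamate | CC(C)N(C(C)C)C(=O)OCC[C@H](C)c1cc(OC)c(OC)cc1OC
A8 | alternative 3 | 4,4,5,5-tetramethyl-2-(2,4,5-trimethoxyphenyl)-1,3,2-dioxaborolane | COc1cc(OC)c(B2OC(C)(C)C(C)(C)O2)cc1OC
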